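**Plan**
Numbering is that of labdane: ring A = C1–C2–C3–C4–C5–C10, ring B = C5–C6–C7–C8–C9–C10, and the C10 methyl defines the β face.
Enabling feature: ring B carries methyls at C8 and C10 and no hydrogen at C10. It can therefore be read as a 2,4-dimethylphenol (oxygen at C7) that lost its aromaticity by gaining a fourth substituent at its para position C10. That substituent is C1, the end of the chain C4–C3–C2–C1 on the neighbouring carbon C5.
Cuts, in retrosynthetic order: C12–C13 (butenolide), C9–C11 (vinyl), the C7 oxygen and the C5–H/C6–OH pair (back to a 9-chloro-5,8-dien-7-one), C1–C10 (ring A), C4–C5 (aryl–lactone bond), C3–C4 (acid dianion plus epoxide).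
Forward order: the benzene ring that becomes ring B is made first and the C1–C4/C19 chain is joined to it as a lactone. Ring A then closes by dearomatisation, ring B is adjusted, and the butenolide is coupled on last.
Stereochemistry: C2 comes from benzyl (S)-glycidyl ether, and C4 from arylation of the lactone enolate anti to the C2 side arm. C10 comes from a chair transition state with the C2 silyloxy group equatorial, and C5 and C6 are set together by syn hydroboration from the α face.
The chlorine on C9 is a spectator in the ring closure. It keeps C8=C9 inert to borane and is later exchanged for the vinyl group C11–C12.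

Key step: step 10

Assumption: the target is taken exactly as drawn in the SMILES. This is the normal labdane series with 10β-CH3, 5α-H, equatorial 2α-OH and 6α-OH, and the hydroxymethyl group (C19) axial on the β face of C4.
Remark: the C7 configuration in 20–22 is of no consequence, because C7 becomes a carbonyl in step 12 and a CH2 group in step 17.

**Step 1**
Reactants: 1 2-chloro-1,3-dimethylbenzene
Product: 2 1,5-dibromo-3-chloro-2,4-dimethylbenzene
Conditions: Br2 (2.1 equiv), FeBr3 (5 mol %), CH2Cl2, 0 °C to rt, dark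
Reagents that add atoms: bromine, BrBr
Why: Electrophilic aromatic bromination, in which each methyl directs ortho/para, so both bromines enter the two equivalent positions flanking the remaining C–H, while the position para to chlorine is meta to both methyls and stays free.

**Step 2**
Reactants: 2 1,5-dibromo-3-chloro-2,4-dimethylbenzene
Product: 5 5-bromo-3-chloro-2,4-dimethylphenol, via aryllithium 3 (not isolated), via lithium aryltrimethoxyborate 4 (not isolated)
Conditions: n-BuLi (1.0 equiv), THF, −78 °C; B(OMe)3, −78 °C to rt; AcOH, 30% H2O2, 0 °C to rt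
Reagents that add atoms: hydrogen peroxide, OO (phenol oxygen); n-butyllithium, [Li]CCCC (lithium of 3 and 4); trimethyl borate, COB(OC)OC (boron and methoxy groups of 4)
Why: The two bromines are equivalent by symmetry, so one equivalent of n-BuLi gives a single aryllithium by bromine–lithium exchange, and borylation followed by peroxide oxidation (1,2-aryl shift from boron to oxygen) installs the C7 oxygen.

**Step 3**
Reactants: 5 5-bromo-3-chloro-2,4-dimethylphenol
Product: 6 1-(benzyloxy)-5-bromo-3-chloro-2,4-dimethylbenzene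
Conditions: BnBr, K2CO3, DMF, rt
Reagents that add atoms: benzyl bromide, BrCc1ccccc1
Why: Williamson ether synthesis masks the acidic phenol for the enolate and hydride steps with a group that leaves by neutral hydrogenolysis.

**Step 4**
Reactants: 7 propanoic acid; 8 benzyl (S)-glycidyl ether
Product: 11 (5S)-5-[(benzyloxy)methyl]-3-methyloxolan-2-one (both C3 epimers), via dilithium propanoate dianion 9 (not isolated), via hydroxy acid 10 (not isolated)
Conditions: LiN(i-Pr)2 (2.1 equiv), THF, 0 to 45 °C; 8, rt; 2 M HCl; TsOH (cat.), toluene, reflux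
Reagents that add atoms: lithium diisopropylamide, [Li]N(C(C)C)C(C)C (lithium of 9 only)
Why: The acid dianion attacks the unsubstituted epoxide carbon in an SN2 ring opening that forms C3–C4 and leaves the C2 stereocentre of 8 untouched, and acid-catalysed lactonisation follows; the epimer mixture at the future C4 is erased in step 5.

**Step 5**
Reactants: 11 (5S)-5-[(benzyloxy)methyl]-3-methyloxolan-2-one; 6 1-(benzyloxy)-5-bromo-3-chloro-2,4-dimethylbenzene
Product: 13 (3S,5S)-3-[5-(benzyloxy)-3-chloro-2,4-dimethylphenyl]-5-[(benzyloxy)methyl]-3-methyloxolan-2-one (aryl trans, methyl cis to the CH2OBn arm), via lithium enolate 12 (not isolated)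
Conditions: LiN(SiMe3)2 (1.2 equiv), toluene, −78 to 0 °C; 6, Pd(dba)2 (5 mol %), P(t-Bu)3 (6 mol %), rt to 60 °C
Reagents that add atoms: lithium hexamethyldisilazide, [Li]N([Si](C)(C)C)[Si](C)(C)C (lithium of 12 only)
Why: Palladium-catalysed α-arylation of a lactone enolate (zerovalent palladium inserts into C–Br rather than the doubly ortho-blocked C–Cl, then transmetalation and reductive elimination) forms C4–C5, and C4 is set because the bulky arylpalladium unit binds the planar enolate on the face anti to the C2 benzyloxymethyl arm.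

**Step 6**
Reactants: 13 aryl lactone
Product: 14 (2S,4S)-5-(benzyloxy)-2-[5-(benzyloxy)-3-chloro-2,4-dimethylphenyl]-2-methylpentane-1,4-diol
Conditions: LiAlH4, THF, 0 °C to rt; H2O work-up
Reagents that add atoms: none
Why: Hydride reduction of the lactone opens it to the primary C19 and secondary C2 alcohols without touching either stereocentre, the benzyl ethers or the aryl chloride.

**Step 7**
Reactants: 14 diol
Product: 15 1,4-bis(tert-butyldimethylsilyl) ether of 14
Conditions: TBSOTf (2.5 equiv), 2,6-lutidine, CH2Cl2, 0 °C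
Reagents that add atoms: tert-butyldimethylsilyl triflate, CC(C)(C)[Si](C)(C)OS(=O)(=O)C(F)(F)F
Why: A silyl triflate with a hindered pyridine base silylates even the neopentyl C19 hydroxyl, giving ethers that survive base, borane, palladium and tin hydride chemistry and fall together at the end.

**Step 8**
Reactants: 15 bis-silyl bis-benzyl ether
Product: 16 5-[(2S,4S)-1,4-bis(tert-butyldimethylsilyloxy)-5-hydroxy-2-methylpentan-2-yl]-3-chloro-2,4-dimethylphenol
Conditions: H2 (1 atm), 10% Pd/C, EtOAc, rt
Reagents that add atoms: none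
Why: Catalytic hydrogenolysis cleaves both benzylic C–O bonds, and in neutral EtOAc the aryl chloride shielded by two ortho methyl groups and the silyl ethers should persist.

**Step 9**
Reactants: 16 phenol alcohol
Product: 17 5-[(2S,4S)-1,4-bis(tert-butyldimethylsilyloxy)-5-iodo-2-methylpentan-2-yl]-3-chloro-2,4-dimethylphenol
Conditions: PPh3, I2, imidazole, CH2Cl2, 0 °C
Reagents that add atoms: iodine, II
Why: Appel iodination, in which the alkoxyphosphonium salt of the primary C1 alcohol is displaced by iodide, whereas an aryloxyphosphonium ion cannot undergo SN2, so the free phenol is left alone.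

**Step 10**
Reactants: 17 iodo phenol
Product: 19 9-chloro-2α,19-bis(tert-butyldimethylsilyloxy)-11,12,13,14,15,16-hexanorlabda-5,8-dien-7-one (10β-methyl), via potassium phenoxide 18 (not isolated)
Conditions: KOt-Bu (1.0 equiv), t-BuOH, 0.005 M, 60 °C
Reagents that add atoms: potassium tert-butoxide, CC(C)(C)[O-].[K+] (potassium of 18 only)
Why: KOt-Bu deprotonates the phenol, and phenoxide 18, an ambident vinylogous enolate, displaces iodide at C1 through its para carbon C10 in an intramolecular SN2 reaction that turns the arene into a cross-conjugated cyclohexa-2,5-dienone. The closest known reaction type is the base-mediated intramolecular para-C-alkylation of phenoxides that carry an ω-halide or sulfonate chain (cyclisation to 4,4-disubstituted dienones), used here in its fused rather than spiro variant. Ring A (C10–C1–C2–C3–C4–C5) closes in the 6-exo-tet mode, of the allowed 6-(enolendo) kind, because the four-atom chain lets C1 meet the C10 p-orbital perpendicular to the ring plane. C10 is the only new stereocentre and is controlled by C2 and C4: in the chair-like transition state the C2 silyloxy group is equatorial and the C10 methyl becomes axial and syn to the axial C4–CH2OTBS arm, whereas attack on the other face would place C2–OTBS, C4–CH3 and C10–CH3 all axial on one side. The step needs C10 to win over oxygen and over the ortho carbon C6: intramolecular O-alkylation would demand a meta-bridged ring, intermolecular O-alkylation is held back by high dilution, the hydrogen-bonding solvent and the soft iodide, and closure onto C6 needs a rotamer about C4–C5 in which a C4 substituent eclipses the C10 methyl (itself buttressed by the C9 chlorine), while the rotamer leading to C10 is the ground-state one. Only one equivalent of base is used, so the β-silyloxy iodide never meets free alkoxide.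

**Step 11**
Reactants: 19 chlorodienone
Product: 22 9-chloro-2α,19-bis(tert-butyldimethylsilyloxy)-11,12,13,14,15,16-hexanorlabd-8-ene-6α,7-diol (5α-H; C7 epimers), via dienyl borate 20 (not isolated), via C6 organoborane 21 (not isolated)
Conditions: BH3·THF (5 equiv), THF, 0 °C to rt; 3 M NaOH, 30% H2O2, 0 °C
Reagents that add atoms: hydrogen peroxide, OO (C6 oxygen); borane–THF, B.C1CCOC1 (boron of 20 and 21)
Why: Borane first reduces the cross-conjugated ketone in the 1,2 sense and then hydroborates the only reactive alkene, trisubstituted C5=C6 (the tetrasubstituted chloroalkene is inert), with boron on C6; syn addition from the α face, opposite the C10 methyl and the axial C4–CH2OTBS arm, and oxidation with retention set 5α-H and 6α-OH in one operation.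

**Step 12**
Reactants: 22 chloro diol
Product: 23 9-chloro-6α-hydroxy-2α,19-bis(tert-butyldimethylsilyloxy)-11,12,13,14,15,16-hexanorlabd-8-en-7-one
Conditions: MnO2 (20 equiv), CH2Cl2, rt
Reagents that add atoms: none
Why: MnO2 oxidises only the allylic C7 carbinol and leaves the saturated C6 carbinol alone, which restores the β-chloroenone needed to activate the C9–Cl bond.

**Step 13**
Reactants: 23 hydroxy chloroenone
Product: 24 6α-hydroxy-2α,19-bis(tert-butyldimethylsilyloxy)-13,14,15,16-tetranorlabda-8,11-dien-7-one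
Conditions: Bu3SnCH=CH2, Pd(PPh3)4 (5 mol %), dioxane, 90 °C
Reagents that add atoms: tributyl(vinyl)stannane, C=C[Sn](CCCC)(CCCC)CCCC
Why: Stille coupling, in which zerovalent palladium inserts into the C9–Cl bond because the C7 carbonyl makes it a vinylogous acid chloride, and vinyl transfer forms C9–C11 with C8=C9 kept in place under base-free conditions that tolerate the free hydroxyl.

**Step 14**
Reactants: 24 vinyl dienone
Product: 25 2α,19-bis(tert-butyldimethylsilyloxy)-13,14,15,16-tetranorlabda-8,11-diene-6α,7β-diol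
Conditions: NaBH4, CeCl3·7H2O, MeOH, −78 to 0 °C
Reagents that add atoms: none
Why: Luche reduction delivers hydride only in the 1,2 sense, and axial attack from the α face should give the pseudo-equatorial 7β-alcohol, a stereocentre that is removed again in step 17.

**Step 15**
Reactants: 25 dienediol; 26 4-bromofuran-2(5H)-one
Product: 28 6α,7β-dihydroxy-2α,19-bis(tert-butyldimethylsilyloxy)labda-8,13-dien-15,16-olide, via B-alkyl borane 27 (not isolated)
Conditions: 9-BBN (3.5 equiv, the excess allows for transient O-borylation), THF, rt; 26, PdCl2(dppf) (5 mol %), AsPh3, Cs2CO3, DMF–H2O, rt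
Reagents that add atoms: 9-borabicyclo[3.3.1]nonane, B1C2CCCC1CCC2 (boron and bicycle of 27 only)
Why: 9-BBN adds in the anti-Markovnikov sense only to the monosubstituted alkene (tetrasubstituted C8=C9 is inert), and the primary alkyl group is then transferred to bromide 26 in a B-alkyl Suzuki–Miyaura coupling that forms C12–C13.

**Step 16**
Reactants: 28 diol butenolide
Product: 29 6α,7β-cyclic thionocarbonate of 28
Conditions: 1,1'-thiocarbonyldiimidazole, DMAP (cat.), toluene, 80 °C
Reagents that add atoms: 1,1'-thiocarbonyldiimidazole, S=C(n1ccnc1)n1ccnc1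
Why: Both hydroxyls add to the thiocarbonyl transfer reagent with loss of imidazole and give the five-membered cyclic thionocarbonate under neutral conditions that the butenolide tolerates.

**Step 17**
Reactants: 29 cyclic thionocarbonate
Product: 31 6α-hydroxy-2α,19-bis(tert-butyldimethylsilyloxy)labda-8,13-dien-15,16-olide, via S-stannyl thiocarbonate 30 (not isolated)
Conditions: Bu3SnH (3 equiv), AIBN (0.2 equiv), toluene, 100 °C; aq KF work-up
Reagents that add atoms: tributyltin hydride, CCCC[SnH](CCCC)CCCC (tin of 30 only)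
Why: Barton-type radical deoxygenation of a cyclic thionocarbonate, in which the stannyl radical adds to sulfur, the adduct fragments at C7–O because that gives the allylic radical, hydrogen transfer occurs at the less hindered terminus C7 so that C8=C9 stays tetrasubstituted, and fluoride work-up frees the 6α-hydroxyl with loss of COS.

**Step 18**
Reactants: 31 bis-silyl ether
Product: 32 2α,6α,19-trihydroxylabda-8,13-dien-15,16-olide (CNP0387838.1)
Conditions: 48% aq HF, MeCN, 0 °C to rt
Reagents that add atoms: none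
Why: Fluoride-driven cleavage of both silyl ethers under mildly acidic conditions spares the butenolide, the tetrasubstituted alkene and all five stereocentres.

**Compound list**
1 | 2-chloro-1,3-dimethylbenzene | Cc1cccc(C)c1Cl | starting material
2 | 1,5-dibromo-3-chloro-2,4-dimethylbenzene | Cc1c(Br)cc(Br)c(C)c1Cl | intermediate
3 | (5-bromo-3-chloro-2,4-dimethylphenyl)lithium | [Li]c1cc(Br)c(C)c(Cl)c1C | intermediate
4 | lithium (5-bromo-3-chloro-2,4-dimethylphenyl)trimethoxyborate | [Li+].CO[B-](OC)(OC)c1cc(Br)c(C)c(Cl)c1C | intermediate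
5 | 5-bromo-3-chloro-2,4-dimethylphenol | Cc1c(O)cc(Br)c(C)c1Cl | intermediate
6 | 1-(benzyloxy)-5-bromo-3-chloro-2,4-dimethylbenzene | Cc1c(OCc2ccccc2)cc(Br)c(C)c1Cl | intermediate
7 | propanoic acid | CCC(=O)O | starting material
8 | benzyl (S)-glycidyl ether | C1O[C@@H]1COCc2ccccc2 | starting material
9 | dilithium propanoate dianion | [Li+].[Li+].CC=C([O-])[O-] | intermediate
10 | (4S)-5-(benzyloxy)-4-hydroxy-2-methylpentanoic acid | CC(C[C@H](O)COCc1ccccc1)C(=O)O | intermediate
11 | (5S)-5-[(benzyloxy)methyl]-3-methyloxolan-2-one | O=C1O[C@H](COCc2ccccc2)CC1C | intermediate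
12 | lithium enolate of 11 | [Li+].[O-]C1=C(C)C[C@@H](COCc2ccccc2)O1 | intermediate
13 | (3S,5S)-3-[5-(benzyloxy)-3-chloro-2,4-dimethylphenyl]-5-[(benzyloxy)methyl]-3-methyloxolan-2-one | O=C1O[C@H](COCc2ccccc2)C[C@@]1(C)c3cc(OCc4ccccc4)c(C)c(Cl)c3C | intermediate
14 | (2S,4S)-5-(benzyloxy)-2-[5-(benzyloxy)-3-chloro-2,4-dimethylphenyl]-2-methylpentane-1,4-diol | Cc1c(OCc2ccccc2)cc([C@@](C)(CO)C[C@H](O)COCc2ccccc2)c(C)c1Cl | intermediate
15 | 1,4-bis(TBS) ether of 14 | Cc1c(OCc2ccccc2)cc([C@@](C)(CO[Si](C)(C)C(C)(C)C)C[C@H](O[Si](C)(C)C(C)(C)C)COCc2ccccc2)c(C)c1Cl | intermediate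
16 | 5-[(2S,4S)-1,4-bis(TBSO)-5-hydroxy-2-methylpentan-2-yl]-3-chloro-2,4-dimethylphenol | Cc1c(O)cc([C@@](C)(CO[Si](C)(C)C(C)(C)C)C[C@H](O[Si](C)(C)C(C)(C)C)CO)c(C)c1Cl | intermediate
17 | 5-[(2S,4S)-1,4-bis(TBSO)-5-iodo-2-methylpentan-2-yl]-3-chloro-2,4-dimethylphenol | Cc1c(O)cc([C@@](C)(CO[Si](C)(C)C(C)(C)C)C[C@H](O[Si](C)(C)C(C)(C)C)CI)c(C)c1Cl | intermediate
18 | potassium phenoxide of 17 | [K+].Cc1c([O-])cc([C@@](C)(CO[Si](C)(C)C(C)(C)C)C[C@H](O[Si](C)(C)C(C)(C)C)CI)c(C)c1Cl | intermediate
19 | 9-chloro-2α,19-bis(TBSO)-hexanorlabda-5,8-dien-7-one | CC1=C(Cl)[C@@]2(C)C[C@@H](O[Si](C)(C)C(C)(C)C)C[C@](C)(CO[Si](C)(C)C(C)(C)C)C2=CC1=O | intermediate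
20 | C7 boryl ether of the 5,8-dien-7-ol | CC1=C(Cl)[C@@]2(C)C[C@@H](O[Si](C)(C)C(C)(C)C)C[C@](C)(CO[Si](C)(C)C(C)(C)C)C2=CC1OB | intermediate
21 | 6α-boryl-5α-H adduct of 20 | CC1=C(Cl)[C@@]2(C)C[C@@H](O[Si](C)(C)C(C)(C)C)C[C@](C)(CO[Si](C)(C)C(C)(C)C)[C@@H]2[C@@H](B)C1OB | intermediate
22 | 9-chloro-2α,19-bis(TBSO)-hexanorlabd-8-ene-6α,7-diol | CC1=C(Cl)[C@@]2(C)C[C@@H](O[Si](C)(C)C(C)(C)C)C[C@](C)(CO[Si](C)(C)C(C)(C)C)[C@@H]2[C@@H](O)C1O | intermediate
23 | 9-chloro-6α-hydroxy-2α,19-bis(TBSO)-hexanorlabd-8-en-7-one | CC1=C(Cl)[C@@]2(C)C[C@@H](O[Si](C)(C)C(C)(C)C)C[C@](C)(CO[Si](C)(C)C(C)(C)C)[C@@H]2[C@@H](O)C1=O | intermediate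
24 | 6α-hydroxy-2α,19-bis(TBSO)-13,14,15,16-tetranorlabda-8,11-dien-7-one | CC1=C(C=C)[C@@]2(C)C[C@@H](O[Si](C)(C)C(C)(C)C)C[C@](C)(CO[Si](C)(C)C(C)(C)C)[C@@H]2[C@@H](O)C1=O | intermediate
25 | 2α,19-bis(TBSO)-13,14,15,16-tetranorlabda-8,11-diene-6α,7β-diol | CC1=C(C=C)[C@@]2(C)C[C@@H](O[Si](C)(C)C(C)(C)C)C[C@](C)(CO[Si](C)(C)C(C)(C)C)[C@@H]2[C@@H](O)[C@@H]1O | intermediate
26 | 4-bromofuran-2(5H)-one | O=C1OCC(Br)=C1 | starting material
27 | C12 B-alkyl-9-BBN derivative of 25 | CC1=C(CCB3C4CCCC3CCC4)[C@@]2(C)C[C@@H](O[Si](C)(C)C(C)(C)C)C[C@](C)(CO[Si](C)(C)C(C)(C)C)[C@@H]2[C@@H](O)[C@@H]1O | intermediate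
28 | 6α,7β-dihydroxy-2α,19-bis(TBSO)labda-8,13-dien-15,16-olide | CC1=C(CCC3=CC(=O)OC3)[C@@]2(C)C[C@@H](O[Si](C)(C)C(C)(C)C)C[C@](C)(CO[Si](C)(C)C(C)(C)C)[C@@H]2[C@@H](O)[C@@H]1O | intermediate
29 | 6α,7β-cyclic thionocarbonate of 28 | CC1=C(CCC3=CC(=O)OC3)[C@@]2(C)C[C@@H](O[Si](C)(C)C(C)(C)C)C[C@](C)(CO[Si](C)(C)C(C)(C)C)[C@@H]2[C@H]4OC(=S)O[C@H]14 | intermediate
30 | 6α-O-[(tributylstannylthio)carbonyl] derivative of 31 | CC1=C(CCC3=CC(=O)OC3)[C@@]2(C)C[C@@H](O[Si](C)(C)C(C)(C)C)C[C@](C)(CO[Si](C)(C)C(C)(C)C)[C@@H]2[C@@H](OC(=O)S[Sn](CCCC)(CCCC)CCCC)C1 | intermediate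
31 | 6α-hydroxy-2α,19-bis(TBSO)labda-8,13-dien-15,16-olide | CC1=C(CCC3=CC(=O)OC3)[C@@]2(C)C[C@@H](O[Si](C)(C)C(C)(C)C)C[C@](C)(CO[Si](C)(C)C(C)(C)C)[C@@H]2[C@@H](O)C1 | intermediate
32 | 2α,6α,19-trihydroxylabda-8,13-dien-15,16-olide (CNP0387838.1) | CC1=C(CCC2=CC(=O)OC2)[C@@]2(C)C[C@@H](O)C[C@](C)(CO)[C@@H]2[C@@H](O)C1 | target

**Step count and risks**
Total step count: 18.
Longest linear sequence: 17 steps (from 1 through steps 1–3 and 5–18).

**Step 5.** Reductive elimination to a quaternary carbon next to an ortho-methyl group may be too slow, so that enolate decay and hydrodebromination take over. Facial selectivity may also erode.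
The fallback runs from 6 and 8 back to 13 and builds the quaternary carbon by alkylation instead of arylation. The enolate of tert-butyl propanoate is arylated with 6 under palladium catalysis, which now has to form only a tertiary centre, to give tert-butyl 2-[5-(benzyloxy)-3-chloro-2,4-dimethylphenyl]propanoate F1. CF3CO2H in CH2Cl2 then frees the 2-arylpropanoic acid F2. Its dianion (LiN(i-Pr)2, 2 equiv) opens epoxide 8 at the CH2 terminus to the γ-hydroxy acid F3 as a pair of C4 epimers. TsOH in toluene lactonises both, and chromatography separates 13 from the cis-aryl lactone F4.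

**Step 10.** The ring may close through the ortho carbon C6 with rearomatisation, or intermolecular O-alkylation may outrun a slow displacement at the β-branched C1.
The fallback runs from 17 back to 19 and blocks C6 before the closure. NBS with catalytic i-Pr2NH in CH2Cl2 brominates the only free ring position of 17 and gives the 6-bromophenol F5. KOt-Bu in t-BuOH then leaves C10 as the only unsubstituted-path carbon nucleophile within reach and gives the 6-bromodienone F6. Bu3SnH with Pd(PPh3)4 in THF at rt replaces the vinylic bromine by hydrogen, the C9–Cl bond reacting far more slowly, and delivers 19.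

**Step 11.** Hydroboration of an alkene flanked by two quaternary carbons may be sluggish, and the C7 oxygen may be lost by boron–oxygen elimination followed by renewed hydroboration.
The fallback runs from 19 back to 23, so step 12 is skipped as well, and uses hydrogen-atom-transfer reduction with oxygen trapping. Mn(dpm)3 (cat., dpm = dipivaloylmethanate), PhSiH3 and O2 in i-PrOH add a hydrogen atom to C5 of the less substituted enone. O2 then adds to the resulting C6 radical, both from the α face, to give the 6α-hydroperoxy ketone F7. P(OEt)3 reduces F7 in the same flask to 23.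

**Further compounds**
F1 | step 5 | tert-butyl 2-[5-(benzyloxy)-3-chloro-2,4-dimethylphenyl]propanoate | CC(C(=O)OC(C)(C)C)c1cc(OCc2ccccc2)c(C)c(Cl)c1C
F2 | step 5 | 2-[5-(benzyloxy)-3-chloro-2,4-dimethylphenyl]propanoic acid | CC(C(=O)O)c1cc(OCc2ccccc2)c(C)c(Cl)c1C
F3 | step 5 | (4S)-5-(benzyloxy)-2-[5-(benzyloxy)-3-chloro-2,4-dimethylphenyl]-4-hydroxy-2-methylpentanoic acid (C2 epimers) | OC(=O)C(C)(C[C@H](O)COCc1ccccc1)c1cc(OCc2ccccc2)c(C)c(Cl)c1C
F4 | step 5 | (3R,5S)-3-[5-(benzyloxy)-3-chloro-2,4-dimethylphenyl]-5-[(benzyloxy)methyl]-3-methyloxolan-2-one | O=C1O[C@H](COCc2ccccc2)C[C@]1(C)c3cc(OCc4ccccc4)c(C)c(Cl)c3C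
F5 | step 10 | 2-bromo-3-[(2S,4S)-1,4-bis(TBSO)-5-iodo-2-methylpentan-2-yl]-5-chloro-4,6-dimethylphenol | Cc1c(O)c(Br)c([C@@](C)(CO[Si](C)(C)C(C)(C)C)C[C@H](O[Si](C)(C)C(C)(C)C)CI)c(C)c1Cl
F6 | step 10 | 6-bromo-9-chloro-2α,19-bis(TBSO)-hexanorlabda-5,8-dien-7-one | CC1=C(Cl)[C@@]2(C)C[C@@H](O[Si](C)(C)C(C)(C)C)C[C@](C)(CO[Si](C)(C)C(C)(C)C)C2=C(Br)C1=O
F7 | step 11 | 9-chloro-6α-hydroperoxy-2α,19-bis(TBSO)-hexanorlabd-8-en-7-one | CC1=C(Cl)[C@@]2(C)C[C@@H](O[Si](C)(C)C(C)(C)C)C[C@](C)(CO[Si](C)(C)C(C)(C)C)[C@@H]2[C@@H](OO)C1=O
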